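**Plan**

- Retrosynthesis: the phenol is masked as a benzyl ether and an ethoxycarbonyl group is placed on C3. The two benzylic bonds flanking the C3–C4 edge are then cut together: the aryl–CH2 bond of the 4-hydroxy-3-methoxybenzyl arm and the C3–CH2 bond of the 3,4,5-trimethoxybenzyl arm.
- Enabling feature: with the lactone numbered O1, C2 (C=O), C3, C4, C5, the benzylic CH2 on C4 is read as the CH2 of a cyclopropane fused across C3–C4. Its C3 carries the lactone carbonyl and an extra ester, so this CH2 is a doubly activated electrophilic carbon.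
- Forward: the γ-lactone and the fused three-membered ring arise together in step 1 from (R)-epichlorohydrin and diethyl malonate. An aryl copper reagent opens the cyclopropane at its CH2 and the enolate is benzylated in the same flask; no ring closes after step 1. Ester removal, C3 equilibration and debenzylation finish the route.
- Stereochemistry: C4 (R) is the epichlorohydrin carbon, carried through the (1S,5R)-bicycle. C3 (R) is fixed at the end by thermodynamic equilibration to the trans lactone.

Key step: step 3

Assumption: the benzyl-protected bromoguaiacol used for the Grignard reagent and 3,4,5-trimethoxybenzyl bromide are taken as purchased catalogue compounds.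

**Route**

Step 1
Reactants: 1 (R)-epichlorohydrin; 2 diethyl malonate
Product: 6 ethyl (1S,5R)-2-oxo-3-oxabicyclo[3.1.0]hexane-1-carboxylate, via chlorohydrin malonate alkoxide 3 (not isolated), via epoxy malonate 4 (not isolated), via cyclopropyl carbinol diester 5 (not isolated)
Conditions: NaOEt (1.05 equiv), 2 (1.1 equiv), EtOH, 0 °C → reflux; AcOH quench; distillation
Reagents that add atoms: none
Why: Tandem malonate alkylation–lactonization in which sodium malonate opens the epoxide of 1 at its CH2 terminus to give 3, the alkoxide expels chloride to form the transposed epoxide 4, a second deprotonation triggers 3-exo-tet opening of that epoxide with inversion to give 5, and the alkoxide of 5 lactonizes onto the cis ester, so that the R centre of 1 becomes C5 (R) of 6 and the obligatory cis ring fusion fixes C1 as S.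

Step 2
Reactants: 7 1-(benzyloxy)-4-bromo-2-methoxybenzene
Product: 8 (4-benzyloxy-3-methoxyphenyl)magnesium bromide
Conditions: Mg turnings (1.2 equiv), I2 (cat.), THF, 45 °C → rt; titrated and used as the THF solution
Reagents that add atoms: magnesium, [Mg]
Why: Grignard formation by insertion of magnesium into the aryl C–Br bond, to which the benzyl and methyl aryl ethers are inert.

Step 3
Reactants: 6 ethyl (1S,5R)-2-oxo-3-oxabicyclo[3.1.0]hexane-1-carboxylate; 8 (4-benzyloxy-3-methoxyphenyl)magnesium bromide; 9 3,4,5-trimethoxybenzyl bromide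
Product: 11 ethyl (3R,4R)-4-(4-benzyloxy-3-methoxybenzyl)-2-oxo-3-(3,4,5-trimethoxybenzyl)tetrahydrofuran-3-carboxylate, via bromomagnesium lactone enolate 10 (not isolated)
Conditions: 8 (1.3 equiv), CuI (0.2 equiv), THF, −30 °C; 6 added, −30 → −10 °C; then DMPU, 9 (1.6 equiv), −10 °C → rt; aq. NH4Cl
Reagents that add atoms: none
Why: Transmetalation of 8 to CuI gives an aryl copper species whose monovalent copper attacks the cyclopropane CH2 (C6) of 6 in an SN2-like homoconjugate addition that breaks the C6–C1 bond; reductive elimination from the trivalent copper alkyl forms the aryl–CH2 bond and releases the chelated enolate 10, which 9 then benzylates on carbon at C3. The closest known reaction types are the CuI-catalysed Grignard opening of this same cyclopropane lactone ester and the alkylation of α-alkoxycarbonyl lactone enolates by benzylic halides, here run back to back in one flask. No ring closes: the three-membered ring opens and the lactone from step 1 is carried through unchanged. C4 of 11 is C5 of 6 and keeps its configuration because the bond that breaks lies on the far side of the CH2, while the quaternary C3 is set under substrate control by approach of 9 to the enolate face anti to the C4 arylmethyl group, giving the 3,4-trans (3R,4R) isomer; this centre is reset in steps 4 and 5, so its selectivity is helpful but not essential. The step needs attack at the CH2 and not at the ring CH or the two carbonyl groups, and C- over O-alkylation; the soft copper nucleophile at low temperature, the strain and double activation of the ring and the lower substitution of the CH2 secure the first, and the chelated magnesium enolate paired with a soft benzylic bromide (DMPU loosening the chelate) secures the second.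

Step 4
Reactants: 11 ethyl (3R,4R)-4-(4-benzyloxy-3-methoxybenzyl)-2-oxo-3-(3,4,5-trimethoxybenzyl)tetrahydrofuran-3-carboxylate
Product: 13 (4R)-4-(4-benzyloxy-3-methoxybenzyl)-3-(3,4,5-trimethoxybenzyl)dihydrofuran-2(3H)-one as a mixture of C3 epimers, via lithium lactone carboxylate 12 (not isolated)
Conditions: LiCl (3 equiv), H2O (2 equiv), DMSO, 150 °C
Reagents that add atoms: none
Why: Krapcho dealkoxycarbonylation, in which chloride dealkylates the ethyl ester by SN2 attack to give 12, which loses CO2 and is protonated at C3 by water without regard to configuration, while C4, the aryl ethers and the lactone are unaffected.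

Step 5
Reactants: 13 (4R)-4-(4-benzyloxy-3-methoxybenzyl)-3-(3,4,5-trimethoxybenzyl)dihydrofuran-2(3H)-one as a mixture of C3 epimers
Product: 14 (3R,4R)-4-(4-benzyloxy-3-methoxybenzyl)-3-(3,4,5-trimethoxybenzyl)dihydrofuran-2(3H)-one
Conditions: KOt-Bu (0.3 equiv), t-BuOH–THF, 0 °C → rt; AcOH
Reagents that add atoms: none
Why: Base-mediated epimerization through reversible deprotonation at C3 should funnel both epimers to the thermodynamically preferred trans-2,3-dibenzyl lactone, with the non-acidic C4 (R) centre dictating 3R and the hindered alkoxide not opening the lactone.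

Step 6
Reactants: 14 (3R,4R)-4-(4-benzyloxy-3-methoxybenzyl)-3-(3,4,5-trimethoxybenzyl)dihydrofuran-2(3H)-one
Product: 15 Hernanol, (3R,4R)-4-(4-hydroxy-3-methoxybenzyl)-3-(3,4,5-trimethoxybenzyl)dihydrofuran-2(3H)-one
Conditions: H2 (1 atm), Pd/C (10 wt % Pd), EtOAc–EtOH, rt
Reagents that add atoms: none
Why: Catalytic hydrogenolysis of the aryl benzyl ether under neutral conditions, which leave the lactone, the methyl ethers, the benzylic C–C bonds and both stereocentres intact.

**Compound list**

1 | (R)-epichlorohydrin | ClC[C@H]1CO1 | starting material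
2 | diethyl malonate | CCOC(=O)CC(=O)OCC | starting material
3 | diethyl 2-[(2R)-3-chloro-2-hydroxypropyl]malonate (present as its sodium alkoxide) | ClC[C@H](O)CC(C(=O)OCC)C(=O)OCC | intermediate (not isolated)
4 | diethyl 2-{[(2R)-oxiran-2-yl]methyl}malonate | CCOC(=O)C(C[C@@H]1CO1)C(=O)OCC | intermediate (not isolated)
5 | diethyl (2R)-2-(hydroxymethyl)cyclopropane-1,1-dicarboxylate (present as its sodium alkoxide) | CCOC(=O)C1(C(=O)OCC)C[C@H]1CO | intermediate (not isolated)
6 | ethyl (1S,5R)-2-oxo-3-oxabicyclo[3.1.0]hexane-1-carboxylate | C1[C@H]2COC(=O)[C@@]12C(=O)OCC | intermediate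
7 | 1-(benzyloxy)-4-bromo-2-methoxybenzene (4-benzyloxy-3-methoxybromobenzene) | COc1cc(Br)ccc1OCc1ccccc1 | starting material
8 | (4-benzyloxy-3-methoxyphenyl)magnesium bromide | COc1cc([Mg]Br)ccc1OCc1ccccc1 | intermediate
9 | 3,4,5-trimethoxybenzyl bromide | COc1cc(CBr)cc(OC)c1OC | starting material
10 | bromomagnesium enolate of ethyl (4R)-4-(4-benzyloxy-3-methoxybenzyl)-2-oxotetrahydrofuran-3-carboxylate | CCOC(=O)C1=C(O[Mg]Br)OC[C@@H]1Cc1ccc(OCc2ccccc2)c(OC)c1 | intermediate (not isolated)
11 | ethyl (3R,4R)-4-(4-benzyloxy-3-methoxybenzyl)-2-oxo-3-(3,4,5-trimethoxybenzyl)tetrahydrofuran-3-carboxylate (benzyl groups trans) | CCOC(=O)[C@@]1(Cc2cc(OC)c(OC)c(OC)c2)[C@@H](Cc2ccc(OCc3ccccc3)c(OC)c2)COC1=O | intermediate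
12 | lithium (3R,4R)-4-(4-benzyloxy-3-methoxybenzyl)-2-oxo-3-(3,4,5-trimethoxybenzyl)tetrahydrofuran-3-carboxylate | [Li+].[O-]C(=O)[C@@]1(Cc2cc(OC)c(OC)c(OC)c2)[C@@H](Cc2ccc(OCc3ccccc3)c(OC)c2)COC1=O | intermediate (not isolated)
13 | (4R)-4-(4-benzyloxy-3-methoxybenzyl)-3-(3,4,5-trimethoxybenzyl)dihydrofuran-2(3H)-one, C3 epimer mixture | COc1cc(C[C@H]2COC(=O)C2Cc2cc(OC)c(OC)c(OC)c2)ccc1OCc1ccccc1 | intermediate
14 | (3R,4R)-4-(4-benzyloxy-3-methoxybenzyl)-3-(3,4,5-trimethoxybenzyl)dihydrofuran-2(3H)-one (trans) | COc1cc(C[C@H]2COC(=O)[C@@H]2Cc2cc(OC)c(OC)c(OC)c2)ccc1OCc1ccccc1 | intermediate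
15 | Hernanol, (3R,4R)-4-(4-hydroxy-3-methoxybenzyl)-3-(3,4,5-trimethoxybenzyl)dihydrofuran-2(3H)-one | COc1cc(C[C@H]2COC(=O)[C@@H]2Cc2cc(OC)c(OC)c(OC)c2)ccc1O | target

**Step count and risks**

Total steps: 6. Longest linear sequence: 5 steps (steps 1, 3, 4, 5, 6 from 1; equally steps 2–6 from 7).

Steps most likely to fail:

1. Step 3. The chelated magnesium enolate may alkylate sluggishly, surplus aryl Grignard may consume the benzylic bromide by copper-catalysed cross-coupling, and some 1,2-addition to the carbonyl groups of 6 may compete. Fallback: the two bond formations are decoupled. Setting out from 6 and 8, the CuI-catalysed opening is run alone and quenched with aqueous NH4Cl, and ethyl (4R)-4-(4-benzyloxy-3-methoxybenzyl)-2-oxotetrahydrofuran-3-carboxylate F1 is isolated as its C3 epimers. F1 is then deprotonated with NaH in THF–DMF at 0 °C and the free sodium enolate is alkylated with 9, again anti to the C4 substituent. The sequence comes back to the route at 11.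

2. Step 4. At 150 °C the hindered quaternary ester may dealkylate slowly, and prolonged heating with chloride may erode the aryl methyl ethers or degrade the lactone. Fallback: setting out from 11, KOH in aqueous EtOH at reflux hydrolyses the ester and opens the lactone to dipotassium 2-[(2R)-1-(4-benzyloxy-3-methoxyphenyl)-3-hydroxypropan-2-yl]-2-(3,4,5-trimethoxybenzyl)malonate F2. Acidification with HCl recloses the ring to (4R)-4-(4-benzyloxy-3-methoxybenzyl)-2-oxo-3-(3,4,5-trimethoxybenzyl)tetrahydrofuran-3-carboxylic acid F3 (C3 epimers). Heating F3 in toluene at 110 °C brings about classical malonic-type decarboxylation, and the sequence comes back to the route at 13.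

3. Step 1. Direct displacement of chloride by the malonate competes with epoxide opening and leads to the enantiomeric lactone, so enantiomeric purity may be eroded; oligomerization of the epoxide may also lower throughput. Fallback: purchased (R)-glycidol (OC[C@@H]1CO1) is converted with Tf2O and 2,6-lutidine in CH2Cl2 at −20 °C into (S)-glycidyl trifluoromethanesulfonate F4. Sodium diethyl malonate (from 2 and NaH in THF at 0 °C) attacks F4 exclusively at the sulfonate-bearing carbon and so delivers epoxy malonate 4 directly, without the chlorohydrin pathway. Catalytic NaOEt in EtOH then carries 4 through 5, and the sequence comes back to the route at 6.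

**Further compounds**

F1 | step 3 | ethyl (4R)-4-(4-benzyloxy-3-methoxybenzyl)-2-oxotetrahydrofuran-3-carboxylate (C3 epimers) | CCOC(=O)C1C(=O)OC[C@@H]1Cc1ccc(OCc2ccccc2)c(OC)c1
F2 | step 4 | dipotassium 2-[(2R)-1-(4-benzyloxy-3-methoxyphenyl)-3-hydroxypropan-2-yl]-2-(3,4,5-trimethoxybenzyl)malonate | [K+].[K+].[O-]C(=O)C(Cc1cc(OC)c(OC)c(OC)c1)(C([O-])=O)[C@H](CO)Cc1ccc(OCc2ccccc2)c(OC)c1
F3 | step 4 | (4R)-4-(4-benzyloxy-3-methoxybenzyl)-2-oxo-3-(3,4,5-trimethoxybenzyl)tetrahydrofuran-3-carboxylic acid (C3 epimers) | OC(=O)C1(Cc2cc(OC)c(OC)c(OC)c2)[C@@H](Cc2ccc(OCc3ccccc3)c(OC)c2)COC1=O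
F4 | step 1 | (S)-glycidyl trifluoromethanesulfonate | O=S(=O)(OC[C@@H]1CO1)C(F)(F)F
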